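Time was the first item at the meeting: the grey flask had been followed for 40.0 h, and the question was how far it goes by 6.0 d.

| flask | solid substrate | reagent | remark | time |
|---|---|---|---|---|
| grey | 10 mM | 8 mM | the very flask that is asked about, followed so far |  |
| blue | 5 mM | 8 mM | run made earlier |  |
| flask | 10 mM | 8.00 mM |  | 6.0 d |

grey run (percent of the solid substrate charged)

| time / h | solid substrate / % | single product / % | other mono adduct / % |
|---|---|---|---|
| 8.00 | 98 | 1 | 0 |
| 15.0 | 98 | 3 | 1 |
| 25.0 | 93 | 2 | 0 |
| 30.0 | 89 | 4 | 0 |
| 40.0 | 92 | 3 | 0 |

blue run (percent of the solid substrate charged)

| time / d | solid substrate / % | single product / % | other mono adduct / % |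
|---|---|---|---|
| 0.833 | 89 | 2 | 1 |
| 1.67 | 77 | 0 | 1 |
| 2.50 | 73 | 2 | 1 |
| 3.00 | 68 | 1 | 1 |
| 4.00 | 61 | 1 | 0 |

(standard deviation of a reading: 2 percentage points)

- as a solid, counted per litre of solution: solid substrate
- the numbers in the tables scatter with a standard deviation of 2 percentage points
- at the start none of the solid substrate is in solution

- the solid substrate standing at 6.0 d, as a percentage of the solid substrate charged (only what is still solid)
- the single product standing at 6.0 d, as a percentage of the solid substrate charged
- the other mono adduct standing at 6.0 d, as a percentage of the solid substrate charged
- the double product standing at 6.0 d, as a percentage of the solid substrate charged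

The first speaker set the zero of the scale: if solid leaves in proportion to the solid present, both flasks lose equal fractions of their charges per day, a ratio of 1. The second speaker reported otherwise. From the last readings, the blue flask had lost 39.0% of its charge in 4.00 d and the grey flask 8.00% in 40.0 h, so the blue daily fraction over the grey one reads 2.03, close to the ratio of charges, though each reading carries a scatter of 2 percentage points. She therefore proposed a loss of apparent zero order in the solid and named the drain, the estimated fraction of the grey charge leaving per day, taken from the mean blue loss over its run, scaled by the charges: 0.0488 d⁻¹.

The third speaker asked whether the reagent lasts. Counting two reagent for each solid lost, he put the demand of the grey flask by 6.0 d at 73.1% of its reagent charge, an estimate less than the charge. The meeting therefore committed to 70.8% solid substrate, mono adducts near their last grey readings, and double product near 26.3%, a figure that counts nothing as standing dissolved.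

The forecast gave more solid than the meeting: solid substrate 74.5%, single product 2.5%, other mono adduct 0.5% and double product 22.5%, holding that “the rate doesn't depend on the amount of solid”.

The grey flask gives solid substrate 69.4%, single product 1.61%, other mono adduct 0.666% and double product 24.0%.

    starting material + reagent → single product + by-product (k = 7.00 M⁻¹ h⁻¹)
    starting material + reagent → other mono adduct + by-product (k = 5.70 M⁻¹ h⁻¹)
    reagent + single product → double product + by-product (k = 17.0 M⁻¹ h⁻¹)
    reagent + other mono adduct → double product + by-product (k = 35.0 M⁻¹ h⁻¹)
    solid substrate ⇌ starting material, rate k5*(cs5 - [starting material]) while solid is left; crystals form when [starting material] > cs5 (solubility = 1.80 mM, k = 0.0140 h⁻¹)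

The meeting's solid figure stands 1.4 points above the grey flask's. The neighbouring flask has the same charges but is read at 10 d. There the drain gives 51.2% solid substrate, although that loss, counted at two reagent per solid, comes to 122% of the reagent charge, more than was charged. That neighbouring flask holds 53.4% solid substrate, with 9.25% of its reagent left and starting material at 8.39%.

(The data were generated by integration from invented constants.)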